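**Assumption:** the target is the C8-linked chalcane–flavan with a (2R,3S)-catechin lower unit and a (1R,2S)-configured upper propyl chain, as read from the SMILES. TBSCl is numbered because it contributes atoms to intermediates.

## Retrosynthetic overview
1. Gambiriin A1 (5) ⇐ global desilylation of the octa-TBS ether 4.
2. 4 ⇐ C1(chalcane)–C8(flavan) bond, made by light-induced C2–O1 heterolysis of one molecule of tetra-O-TBS-catechin 3 and Friedel–Crafts capture of the benzylic cation by C8 of a second molecule of 3.
3. 3 ⇐ (+)-catechin (1), which supplies both halves and four of the five stereocentres; the fifth (benzylic C1) is set by 1,2-induction from the catechin C3 carbinol.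
4. Ring order: no ring is built. The lower flavan is carried intact from 1; the upper pyran ring is opened in the key step.

## Route

**Step 1**
Reactants: 1, (+)-catechin [(2R,3S)-2-(3,4-dihydroxyphenyl)chromane-3,5,7-triol, dried]; 2, tert-butyldimethylsilyl chloride
Product: 3, (2R,3S)-2-[3,4-bis(TBSO)phenyl]-5,7-bis(TBSO)chroman-3-ol (phenols silylated, 3-OH free)
Conditions: TBSCl (4.4 equiv), imidazole (10 equiv), DMF, 0 °C → rt, Ar
Reagents that add atoms: TBSCl, CC(C)(C)[Si](C)(C)Cl
Why: Chemoselective O-silylation, since the four phenols react much faster than the hindered secondary 3-OH; imidazole is too weak a base to open the pyran ring, so C2 and C3 are untouched.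

**Step 2**
Reactants: 3 (two molecules; one is the electrophile precursor, one the nucleophile)
Product: 4, (2R,3S)-2-[3,4-bis(TBSO)phenyl]-8-{(1R,2S)-1-[3,4-bis(TBSO)phenyl]-2-hydroxy-3-[2-hydroxy-4,6-bis(TBSO)phenyl]propyl}-5,7-bis(TBSO)chroman-3-ol
Conditions: hν (≈300 nm), degassed HFIP/CH2Cl2 (4:1), 0.3 M, 0 °C, FEP flow reactor (1 mm path), ~40% conversion per pass; recovered 3 recycled after removal of any C2-epimer
Reagents that add atoms: none
Why: Proposed new method: singlet excitation of the 4-silyloxybenzyl aryl ether (C2–O1) in strongly ionising, non-nucleophilic HFIP should cause heterolysis to a 4-silyloxy-stabilised benzylic cation (the phenoxide is protonated by solvent), which is captured at C8 of a ground-state molecule of 3 (C6 is flanked by two OTBS groups, and C8 is the intrinsically more nucleophilic flavan position); A(1,3) strain places the C3–H in the cation plane, so the arene adds anti to the bulky 2-hydroxy-4,6-disilyloxybenzyl group, on the face opposite the departed O1, giving 1R next to the retained 2S carbinol; the process is redox- and proton-neutral, and the closest known reaction types are the photosolvolytic pyran-ring opening of O-methylated flavan-3-ols with capture by solvent or phloroglucinol, and the thermal quinone-methide self-condensation of catechin.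

**Step 3**
Reactants: 4
Product: 5, gambiriin A1, (2R,3S)-2-(3,4-dihydroxyphenyl)-8-[(1R,2S)-1-(3,4-dihydroxyphenyl)-2-hydroxy-3-(2,4,6-trihydroxyphenyl)propyl]chromane-3,5,7-triol
Conditions: KHF2 (excess), MeOH/THF (2:1), rt, Ar; Sephadex LH-20
Reagents that add atoms: none
Why: Fluoride cleavage of aryl silyl ethers (Si–F bond formation) in a mildly acidic medium, which avoids phenoxides and therefore quinone-methide epimerisation and air oxidation; no C–C bond or stereocentre is touched.

## Compound list
1 | (+)-catechin | Oc1cc(O)c2c(c1)O[C@H](c1ccc(O)c(O)c1)[C@@H](O)C2 | starting material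
2 | tert-butyldimethylsilyl chloride | CC(C)(C)[Si](C)(C)Cl | starting material
3 | 5,7,3',4'-tetra-O-TBS-(+)-catechin | CC(C)(C)[Si](C)(C)Oc1cc(O[Si](C)(C)C(C)(C)C)c2c(c1)O[C@H](c1ccc(O[Si](C)(C)C(C)(C)C)c(O[Si](C)(C)C(C)(C)C)c1)[C@@H](O)C2 | intermediate
4 | octa-O-TBS gambiriin A1 (upper A-ring 2-OH and both secondary OH free) | CC(C)(C)[Si](C)(C)Oc1cc(O)c(C[C@H](O)[C@H](c2ccc(O[Si](C)(C)C(C)(C)C)c(O[Si](C)(C)C(C)(C)C)c2)c2c(O[Si](C)(C)C(C)(C)C)cc(O[Si](C)(C)C(C)(C)C)c3c2O[C@H](c2ccc(O[Si](C)(C)C(C)(C)C)c(O[Si](C)(C)C(C)(C)C)c2)[C@@H](O)C3)c(O[Si](C)(C)C(C)(C)C)c1 | intermediate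
5 | gambiriin A1 | Oc1cc(O)c(C[C@H](O)[C@H](c2ccc(O)c(O)c2)c2c(O)cc(O)c3c2O[C@H](c2ccc(O)c(O)c2)[C@@H](O)C3)c(O)c1 | target

## Summary
Total steps: 3. Longest linear sequence: 3.

Steps most likely to fail:

1. **Step 2 (proposed new step).** Risks: reclosure of the cation competes with intermolecular capture and epimerises C2 of monomer 3 (the epimer would then act as a nucleophile); minor C6 attack; imperfect facial selectivity; secondary photolysis of the flavan unit in 4. Fallback (known chemistry): drop the protecting groups and the photochemical step, and use the documented thermal self-condensation of unprotected (+)-catechin in hot water, which proceeds through the ground-state p-quinone methide; separate gambiriin A1 from the C6-linked isomer by Sephadex LH-20 and reversed-phase HPLC.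

2. **Step 3.** Risks: incomplete eightfold desilylation, and oxidation or loss of the free polyphenol during isolation. Fallback: fluoride-triggered in-situ peracetylation (CsF, Ac2O, DMF) to the undeca-acetate, purification on silica, then mild deacetylation (NH4OAc, aqueous MeOH), so that a stable, chromatographable intermediate is isolated instead of the free polyphenol.

3. **Step 1.** Risks: mixtures of tri-, tetra- and penta-silyl ethers. Fallback: exhaustive silylation to the penta-TBS ether (TBSOTf, 2,6-lutidine), then selective acidic cleavage of the single alkyl silyl ether (CSA, MeOH/CH2Cl2, 0 °C), relying on aryl TBS ethers being more acid-stable than alkyl TBS ethers.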